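**Retrosynthetic overview**

1. Target 24 ⇐ quinone 23 ⇐ bis(methyl ether) 22 (late oxidative O‑demethylation, then reduction). Ring C is closed last: the C–CH2 bond at the aryl‑bearing ring‑fusion carbon comes from intramolecular enolate alkylation by the (Z)‑allylic chain on the benzylic CH, which completes the benzobicyclo[3.2.1]octadiene.
2. Ring A ⇐ (2‑prenyl‑1H‑inden‑3‑yl)(methoxy)carbene–Cr(CO)5 + HC≡CH + CO; the C(=O)–C(quaternary, prenyl) bond and the CH–C(O) bond form together. Enabling feature: ring A is a cyclohex‑2‑ene‑1,4‑dione (O=C–CH=CH–C=O) closed by two adjacent sp3 ring‑fusion carbons, the prenyl‑bearing one quaternary. It is a 1,4‑dioxygenated six‑membered ring that cannot aromatise, i.e. a benzannulation arrested at the cyclohexadienone.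
3. Carbene complex ⇐ indene‑3‑carboxylic acid ⇐ enol triflate ⇐ 2‑prenyl‑3‑alkenylindan‑1‑one ⇐ Rh‑catalysed asymmetric alkenyl addition to 4,7‑dimethoxyindenone. This single catalyst‑set centre (the future bridgehead CH) directs both quaternary carbons.
4. Ring order: arene B and the five‑membered ring (bought as the indanone) → ring A (key step) → ring C (alkylation).

Key step: step 10

Remark: the (3R) sense of the Rh/(R)‑BINAP addition in step 5 is assigned by analogy with cyclopent‑2‑enone; the antipodal ligand is to be used if the sense is the opposite.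

**Route**

Step 1
Reactants: 1 prop‑2‑yn‑1‑ol
Product: 3 (2Z)‑3‑iodo‑2‑methylprop‑2‑en‑1‑ol, via chelated alkenylmagnesium alkoxide 2 (not isolated)
Conditions: MeMgBr (2.5 equiv), CuI (10 mol%), THF/Et2O, −10 °C → rt; then I2, −78 → 0 °C; aq. NH4Cl
Reagents that add atoms: methylmagnesium bromide, C[Mg]Br; iodine, II
Why: Copper‑catalysed anti‑carbomagnesiation of the propargylic alkoxide gives the O‑chelated (Z)‑alkenylmagnesium, and iodinolysis with retention leaves iodine cis to CH2OH.

Step 2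
Reactants: 3 (2Z)‑3‑iodo‑2‑methylprop‑2‑en‑1‑ol
Product: 4 tert‑butyl{[(2Z)‑3‑iodo‑2‑methylprop‑2‑en‑1‑yl]oxy}dimethylsilane
Conditions: TBSCl, imidazole, CH2Cl2, 0 °C → rt
Reagents that add atoms: tert‑butyl(chloro)dimethylsilane, CC(C)(C)[Si](C)(C)Cl
Why: Routine silyl ether formation on a primary alcohol, needed to carry the allylic oxygen through the enolate, triflation and chromium steps.

Step 3
Reactants: 4 tert‑butyl{[(2Z)‑3‑iodo‑2‑methylprop‑2‑en‑1‑yl]oxy}dimethylsilane
Product: 5 tert‑butyldimethyl{[(2Z)‑2‑methyl‑3‑(4,4,5,5‑tetramethyl‑1,3,2‑dioxaborolan‑2‑yl)prop‑2‑en‑1‑yl]oxy}silane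
Conditions: B2pin2, PdCl2(dppf) (3 mol%), KOPh, toluene, 50 °C
Reagents that add atoms: bis(pinacolato)diboron, CC1(C)OB(OC1(C)C)B1OC(C)(C)C(C)(C)O1
Why: Miyaura borylation of an alkenyl iodide proceeds with retention of alkene geometry, and phenoxide as base suppresses Suzuki homocoupling.

Step 4
Reactants: 6 4,7‑dimethoxy‑2,3‑dihydro‑1H‑inden‑1‑one
Product: 7 4,7‑dimethoxy‑1H‑inden‑1‑one
Conditions: IBX (2.5 equiv), DMSO/fluorobenzene, 70 °C; used without storage
Reagents that add atoms: none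
Why: IBX dehydrogenation of a benzo‑fused cyclopentanone through its enol gives the indenone, the Michael acceptor for the asymmetric step.

Step 5
Reactants: 7 4,7‑dimethoxy‑1H‑inden‑1‑one; 5 the (Z)‑alkenyl pinacol boronate
Product: 8 (3R)‑3‑[(1Z)‑3‑{[tert‑butyl(dimethyl)silyl]oxy}‑2‑methylprop‑1‑en‑1‑yl]‑4,7‑dimethoxy‑2,3‑dihydro‑1H‑inden‑1‑one
Conditions: [Rh(OH)(cod)]2 (2.5 mol%), (R)‑BINAP (5.5 mol%), dioxane/H2O 10:1, 50 °C
Reagents that add atoms: none
Why: Rhodium‑catalysed asymmetric 1,4‑addition of an alkenylboron reagent to a cyclic enone; the bisphosphine differentiates the enone faces and sets the (3R) centre, and alkene geometry is retained through transmetalation.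

Step 6
Reactants: 8 the (3R)‑3‑alkenylindanone; 9 1‑bromo‑3‑methylbut‑2‑ene
Product: 10 (2S,3S)‑3‑[(1Z)‑3‑{[tert‑butyl(dimethyl)silyl]oxy}‑2‑methylprop‑1‑en‑1‑yl]‑4,7‑dimethoxy‑2‑(3‑methylbut‑2‑en‑1‑yl)‑2,3‑dihydro‑1H‑inden‑1‑one (2,3‑trans)
Conditions: LiHMDS (1.05 equiv), THF, −78 °C; then 9, −78 → 0 °C
Reagents that add atoms: none
Why: Lithium enolate alkylation at the only enolisable α‑carbon; the prenyl group should enter anti to the C3 substituent, though this centre becomes sp2 in step 7.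

Step 7
Reactants: 10 the 2‑prenyl‑3‑alkenylindanone
Product: 11 (1S)‑1‑[(1Z)‑3‑{[tert‑butyl(dimethyl)silyl]oxy}‑2‑methylprop‑1‑en‑1‑yl]‑4,7‑dimethoxy‑2‑(3‑methylbut‑2‑en‑1‑yl)‑1H‑inden‑3‑yl trifluoromethanesulfonate
Conditions: Tf2O (1.3 equiv), 2,6‑di‑tert‑butyl‑4‑methylpyridine (1.5 equiv), CH2Cl2, 0 °C → rt
Reagents that add atoms: trifluoromethanesulfonic anhydride, O=S(=O)(OS(=O)(=O)C(F)(F)F)C(F)(F)F
Why: Enol triflate formation under hindered‑pyridine buffering; only C2 can enolise, and the absence of strong base protects the new doubly activated indene C1–H.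

Step 8
Reactants: 11 the indenyl triflate
Product: 12 (1S)‑1‑[(1Z)‑3‑{[tert‑butyl(dimethyl)silyl]oxy}‑2‑methylprop‑1‑en‑1‑yl]‑4,7‑dimethoxy‑2‑(3‑methylbut‑2‑en‑1‑yl)‑1H‑indene‑3‑carboxylic acid
Conditions: Pd(OAc)2 (5 mol%), dppf (6 mol%), CO (1 atm), KOAc (4 equiv), DMF/H2O 20:1, 60 °C; mild acidic work‑up
Reagents that add atoms: carbon monoxide, [C-]#[O+]; water, O
Why: Palladium‑catalysed hydroxycarbonylation of an enol triflate (oxidative addition, CO insertion, capture of the acyl‑palladium); the product is held as the carboxylate, which does not acidify the indene C1–H.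

Step 9
Reactants: 12 the indene‑3‑carboxylic acid; 13 hexacarbonylchromium
Product: 16 pentacarbonyl[(methoxy){(1S)‑1‑[(1Z)‑3‑{[tert‑butyl(dimethyl)silyl]oxy}‑2‑methylprop‑1‑en‑1‑yl]‑4,7‑dimethoxy‑2‑(3‑methylbut‑2‑en‑1‑yl)‑1H‑inden‑3‑yl}methylidene]chromium(0), via acid chloride 14 (not isolated), via sodium acylchromate 15 (not isolated)
Conditions: (a) 1‑chloro‑N,N,2‑trimethylprop‑1‑en‑1‑amine, CH2Cl2, 0 °C; (b) Na2Cr(CO)5 [from 13, Na (2 equiv), naphthalene, THF, −78 °C], THF, −78 → 0 °C; (c) Me3OBF4, CH2Cl2, 0 °C; chromatography under argon, used at once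
Reagents that add atoms: trimethyloxonium tetrafluoroborate, C[O+](C)C.F[B-](F)(F)F (O‑methyl group); sodium, [Na] (counter‑ion of 15 only); 1‑chloro‑N,N,2‑trimethylprop‑1‑en‑1‑amine, CC(C)=C(Cl)N(C)C (chlorine of 14 only)
Why: Acylation of the pentacarbonylchromate dianion by an acid chloride and O‑methylation of the acyl chromate is the organolithium‑free route to Fischer alkoxycarbene complexes, chosen because a vinyllithium or amine base would ionise the indene C1–H.

Step 10
Reactants: 16 the indenyl(methoxy)carbene complex; 17 ethyne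
Product: 19 (9R,9aS)‑9‑[(1Z)‑3‑{[tert‑butyl(dimethyl)silyl]oxy}‑2‑methylprop‑1‑en‑1‑yl]‑4,5,8‑trimethoxy‑9a‑(3‑methylbut‑2‑en‑1‑yl)‑9,9a‑dihydro‑1H‑fluoren‑1‑one, via Cr(CO)3‑bound dienylketene 18 (not isolated)
Conditions: ethyne (1 atm, saturated solution), THF (0.02 M), 50 °C, sealed vessel; then air, MeCN, rt
Reagents that add atoms: none
Why: Thermal loss of CO from 16, coordination and insertion of ethyne give a vinylcarbene that inserts CO to the chromium‑bound dienylketene 18, whose six‑electron electrocyclisation onto C2 of the indene and loss of the metal should deliver the 2,4‑cyclohexadienone; this is the Dötz benzannulation in its cyclohexadienone mode, as known for β,β‑disubstituted alkenyl alkoxycarbene complexes. Ring A closes by a disrotatory 6π electrocyclisation (ketene carbon to the fully substituted alkene terminus), and because that terminus carries the prenyl group the dienone cannot tautomerise to a phenol. The new quaternary stereocentre is controlled by the adjacent C1 centre: the ketene carbon should bond to C2 on the face anti to the C1 alkenyl chain, which places prenyl cis to that chain as the target requires. The step needs CO insertion to win over five‑ring closure (favoured by the alkoxy carbene, THF and moderate temperature), a single alkyne insertion (high dilution under 1 atm ethyne; ethyne is symmetrical, so no regiochemical issue arises), and the unactivated prenyl and side‑chain alkenes to remain spectators.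

Step 11
Reactants: 19 the tricyclic 4‑methoxydienone
Product: 20 (4aR,9R,9aS)‑9‑[(1Z)‑3‑hydroxy‑2‑methylprop‑1‑en‑1‑yl]‑5,8‑dimethoxy‑9a‑(3‑methylbut‑2‑en‑1‑yl)‑9,9a‑dihydro‑1H‑fluorene‑1,4(4aH)‑dione
Conditions: 1 M aq. HCl, THF, 0 °C → rt, under argon
Reagents that add atoms: water, O
Why: Aqueous acid hydrolyses the dienol methyl ether to the 2‑ene‑1,4‑dione (C‑protonation should give the cis ring fusion) and cleaves the primary silyl ether; the quaternary C9a blocks aromatisation.

Step 12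
Reactants: 20 the ene‑dione allylic alcohol
Product: 22 bis(O‑methyl) ether of the target, via allylic mesylate 21 (not isolated)
Conditions: MsCl, Et3N, CH2Cl2, −20 °C; then DBU, 0 °C → rt
Reagents that add atoms: methanesulfonyl chloride, CS(=O)(=O)Cl (mesyl group of 21 only)
Why: Intramolecular C‑alkylation of the doubly stabilised (α‑aryl, ene‑dione) enolate by the (Z)‑allylic mesylate is a 6‑exo‑tet closure with the cis alkene inside the new ring; the chain can only reach the enolate carbon from its own face, which fixes the second quaternary centre and closes the bicyclo[3.2.1] bridge.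

Step 13
Reactants: 22 bis(O‑methyl) ether of the target
Product: 23 ring‑B p‑quinone of the target
Conditions: (NH4)2Ce(NO3)6 (2.2 equiv), MeCN/H2O 4:1, 0 °C
Reagents that add atoms: water, O
Why: Cerium(IV) oxidative demethylation of a 1,4‑dimethoxyarene (electron transfer, water capture, loss of methanol) gives the p‑quinone; isolated alkenes and the non‑aromatisable ene‑dione should be spectators.

Step 14
Reactants: 23 ring‑B p‑quinone
Product: 24 target CNP0166383.1
Conditions: Na2S2O4, EtOAc/H2O, rt, brief; degassed work‑up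
Reagents that add atoms: none
Why: Dithionite reduces a p‑quinone to the hydroquinone much faster than it attacks the ene‑dione of ring A.

**Compound list**

1 | prop‑2‑yn‑1‑ol | C#CCO | starting material
2 | bromomagnesium (2Z)‑3‑(bromomagnesio)‑2‑methylprop‑2‑en‑1‑olate | C/C(CO[Mg]Br)=C/[Mg]Br | intermediate
3 | (2Z)‑3‑iodo‑2‑methylprop‑2‑en‑1‑ol | C/C(CO)=C/I | intermediate
4 | tert‑butyl{[(2Z)‑3‑iodo‑2‑methylprop‑2‑en‑1‑yl]oxy}dimethylsilane | C/C(CO[Si](C)(C)C(C)(C)C)=C/I | intermediate
5 | tert‑butyldimethyl{[(2Z)‑2‑methyl‑3‑(pinacolboryl)prop‑2‑en‑1‑yl]oxy}silane | C/C(CO[Si](C)(C)C(C)(C)C)=C/B1OC(C)(C)C(C)(C)O1 | intermediate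
6 | 4,7‑dimethoxy‑2,3‑dihydro‑1H‑inden‑1‑one | COc1ccc(OC)c2C(=O)CCc12 | starting material
7 | 4,7‑dimethoxy‑1H‑inden‑1‑one | COc1ccc(OC)c2C(=O)C=Cc12 | intermediate
8 | (3R)‑3‑[(1Z)‑3‑(TBSO)‑2‑methylprop‑1‑en‑1‑yl]‑4,7‑dimethoxyindan‑1‑one | C/C(CO[Si](C)(C)C(C)(C)C)=C/[C@H]1CC(=O)c2c(OC)ccc(OC)c12 | intermediate
9 | 1‑bromo‑3‑methylbut‑2‑ene | CC(C)=CCBr | starting material
10 | (2S,3S)‑3‑[(1Z)‑3‑(TBSO)‑2‑methylprop‑1‑en‑1‑yl]‑4,7‑dimethoxy‑2‑prenylindan‑1‑one (trans) | C/C(CO[Si](C)(C)C(C)(C)C)=C/[C@H]1[C@H](CC=C(C)C)C(=O)c2c(OC)ccc(OC)c12 | intermediate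
11 | (1S)‑1‑[(1Z)‑3‑(TBSO)‑2‑methylprop‑1‑en‑1‑yl]‑4,7‑dimethoxy‑2‑prenyl‑1H‑inden‑3‑yl triflate | C/C(CO[Si](C)(C)C(C)(C)C)=C/[C@H]1C(CC=C(C)C)=C(OS(=O)(=O)C(F)(F)F)c2c(OC)ccc(OC)c12 | intermediate
12 | (1S)‑1‑[(1Z)‑3‑(TBSO)‑2‑methylprop‑1‑en‑1‑yl]‑4,7‑dimethoxy‑2‑prenyl‑1H‑indene‑3‑carboxylic acid | C/C(CO[Si](C)(C)C(C)(C)C)=C/[C@H]1C(CC=C(C)C)=C(C(=O)O)c2c(OC)ccc(OC)c12 | intermediate
13 | hexacarbonylchromium(0) | O=C=[Cr](=C=O)(=C=O)(=C=O)(=C=O)=C=O | starting material
14 | acid chloride of 12 | C/C(CO[Si](C)(C)C(C)(C)C)=C/[C@H]1C(CC=C(C)C)=C(C(=O)Cl)c2c(OC)ccc(OC)c12 | intermediate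
15 | sodium pentacarbonyl(acyl)chromate derived from 14 | C/C(CO[Si](C)(C)C(C)(C)C)=C/[C@H]1C(CC=C(C)C)=C(C([O-])=[Cr](=C=O)(=C=O)(=C=O)(=C=O)=C=O)c2c(OC)ccc(OC)c12.[Na+] | intermediate
16 | pentacarbonyl[(methoxy)(indenyl)methylidene]chromium(0), (1S) at the indene CH | C/C(CO[Si](C)(C)C(C)(C)C)=C/[C@H]1C(CC=C(C)C)=C(C(OC)=[Cr](=C=O)(=C=O)(=C=O)(=C=O)=C=O)c2c(OC)ccc(OC)c12 | intermediate
17 | ethyne | C#C | starting material
18 | dienylketene O=C=CH–CH=C(OMe)–indenyl, (E) at the enol ether, bound to Cr(CO)3 | C/C(CO[Si](C)(C)C(C)(C)C)=C/[C@H]1C(CC=C(C)C)=C(/C(OC)=C\C=C=O)c2c(OC)ccc(OC)c12.O=C=[Cr](=C=O)=C=O | intermediate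
19 | (9R,9aS)‑9‑[(1Z)‑3‑(TBSO)‑2‑methylprop‑1‑en‑1‑yl]‑4,5,8‑trimethoxy‑9a‑prenyl‑9,9a‑dihydro‑1H‑fluoren‑1‑one | CC(C)=CC[C@@]12C(=O)C=CC(OC)=C1c1c(OC)ccc(OC)c1[C@H]2/C=C(/C)CO[Si](C)(C)C(C)(C)C | intermediate
20 | (4aR,9R,9aS)‑9‑[(1Z)‑3‑hydroxy‑2‑methylprop‑1‑en‑1‑yl]‑5,8‑dimethoxy‑9a‑prenyl‑9,9a‑dihydro‑1H‑fluorene‑1,4(4aH)‑dione | CC(C)=CC[C@@]12C(=O)C=CC(=O)[C@@H]1c1c(OC)ccc(OC)c1[C@H]2/C=C(/C)CO | intermediate
21 | methanesulfonate of 20 | CC(C)=CC[C@@]12C(=O)C=CC(=O)[C@@H]1c1c(OC)ccc(OC)c1[C@H]2/C=C(/C)COS(C)(=O)=O | intermediate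
22 | bis(O‑methyl) ether of the target: (S) at the prenyl carbon, (R) at the aryl‑bearing quaternary carbon, (R) at the bridgehead CH | CC(C)=CC[C@@]12C(=O)C=CC(=O)[C@@]13CC(C)=C[C@@H]2c1c(OC)ccc(OC)c13 | intermediate
23 | ring‑B p‑quinone of the target, configuration unchanged | CC(C)=CC[C@@]12C(=O)C=CC(=O)[C@@]13CC(C)=C[C@@H]2C=1C(=O)C=CC(=O)C13 | intermediate
24 | CNP0166383.1: hydroquinone‑fused benzobicyclo[3.2.1]octadiene with cis‑fused cyclohex‑2‑ene‑1,4‑dione, prenyl syn to the CH2 of the cyclohexene bridge | CC(C)=CC[C@@]12C(=O)C=CC(=O)[C@@]13CC(C)=C[C@@H]2c1c(O)ccc(O)c13 | target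

**Totals**

Total step count: 14. Longest linear sequence: 13 steps (1 → 2 → 3 → 5 → … → 14); from indanone 6 it is 11 steps.

**Steps most likely to fail**

Risk 1, step 9. Once C3 of the indene carries an acyl or carbene group, its C1–H is strongly acidified. Ionisation to the planar indenide, or dehydrochlorination of 14 to a ketene by the basic metalate, would erode the configuration set in step 5 before the annulation fixes it. Fallback: the stereochemical burden is moved from retention to separation. Partly racemised 16 is taken through step 10 as written, and 19 is freed from its mirror image, the enantiomer of 19 F1, by preparative chromatography on a chiral stationary phase (supercritical CO2/alcohol). This fallback sets out from 16 and comes back to the route at 19.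

Risk 2, step 10. A second ethyne may insert into the vinylcarbene before CO does (oligomerisation), or the ring may close without CO insertion to a five‑membered ring, so that little dienone forms. Fallback: the two‑carbon unit is brought in masked. Complex 16 is heated with ethynyltrimethylsilane in THF; the bulky silyl group should stop at one insertion and end up next to the new carbonyl, giving the 2‑(trimethylsilyl)dienone F2. TBAF buffered with AcOH in THF should then remove the C‑silyl group by protodesilylation together with the O‑silyl group, giving the desilylated dienol ether alcohol F3. The aqueous acid of step 11 hydrolyses F3 to 20. This fallback sets out from 16 and comes back at 20.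

Risk 3, step 12. The tertiary enolate carbon is flanked by the methoxyarene and by the quaternary prenyl carbon on the same face. Direct displacement may therefore lose to elimination of the allylic mesylate to a diene, to intermolecular reaction, or to (Z)→(E) isomerisation of the electrophile, after which the chain can no longer reach. Fallback: a palladium π‑allyl closure that does not depend on alkene geometry. Alcohol 20 is converted with methyl chloroformate and pyridine into the allylic methyl carbonate F4. Pd2(dba)3/dppe in THF then ionises it; the methoxide released forms the enolate, π–σ–π isomerisation lets the allyl terminus reach the enolate carbon, and intramolecular Tsuji–Trost alkylation gives 22. This fallback sets out from 20 and comes back at 22.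

**Further compounds**

F1 | step 9 | enantiomer of 19 (removed on the chiral phase) | CC(C)=CC[C@]12C(=O)C=CC(OC)=C1c1c(OC)ccc(OC)c1[C@@H]2/C=C(/C)CO[Si](C)(C)C(C)(C)C
F2 | step 10 | (9R,9aS)‑9‑[(1Z)‑3‑(TBSO)‑2‑methylprop‑1‑en‑1‑yl]‑4,5,8‑trimethoxy‑9a‑prenyl‑2‑(trimethylsilyl)‑9,9a‑dihydro‑1H‑fluoren‑1‑one | CC(C)=CC[C@@]12C(=O)C([Si](C)(C)C)=CC(OC)=C1c1c(OC)ccc(OC)c1[C@H]2/C=C(/C)CO[Si](C)(C)C(C)(C)C
F3 | step 10 | (9R,9aS)‑9‑[(1Z)‑3‑hydroxy‑2‑methylprop‑1‑en‑1‑yl]‑4,5,8‑trimethoxy‑9a‑prenyl‑9,9a‑dihydro‑1H‑fluoren‑1‑one | CC(C)=CC[C@@]12C(=O)C=CC(OC)=C1c1c(OC)ccc(OC)c1[C@H]2/C=C(/C)CO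
F4 | step 12 | allylic methyl carbonate of 20 | CC(C)=CC[C@@]12C(=O)C=CC(=O)[C@@H]1c1c(OC)ccc(OC)c1[C@H]2/C=C(/C)COC(=O)OC
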